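**Plan**
1. Numbering (germacranolide style): C1=C2 (Z), C3 ketone, C4–H bearing C15H2OH, C5H2, C6–O (lactone), C7, C8–O-angelate, C9H2, C10(CH3)(OH), C11(=C13H2)–C12(=O). The aldol triad C3(=O)–C4H–C15H2OH is read as a 2-isoxazoline, so the retrosynthesis first cuts C3–C4 (together with O–C15) by a retro nitrile oxide–alkene cycloaddition across the ten-membered ring. The Z-C1=C2 olefin next to C3 and an allyl terminus C4=C15 on C6 of the trans-lactone make this closure possible.
2. The open chain is then cut at C7–C8 and C11–C13 (dithiane acyl anion added 1,4 to butenolide 11, enolate trapped by CH2O), at C1=C2 (Z-selective Wittig), at C8–C9 (epoxide opening) and at the angelate C–O bond.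
3. Forward: fragment 6 (C8–C10, C1–C3) and butenolide 11 (C4–C7, C11, C12, C15) are joined, which completes the substituted γ-lactone ring first. C8 is then reduced and acylated. The ten-membered carbocycle and a temporary isoxazoline ring close together in step 15. Last, the exocyclic methylene is unmasked and the isoxazoline is opened to the β-hydroxy ketone.
4. Stereochemistry: C10 from (S)-2-methylglycidol 1; C6 from lactone tosylate 7; C7 (and temporary C11) by anti addition to the butenolide; C8 by reduction directed by the C10 hydroxyl; C4 in the cycloaddition under control of C6; Z-C1=C2 from the Wittig step, then locked in a lactol; angelate geometry from angelic acid.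

Key step: step 15

Remark: the target is treated as the open Z-γ-hydroxy enone drawn; ring–chain tautomerism to the C3/C10 hemiketal would not change the route.

Step 1
Reactants: 1 (S)-(2-methyloxiran-2-yl)methanol
Product: 2 (R)-tert-butyldimethyl[(2-methyloxiran-2-yl)methoxy]silane
Conditions: TBSCl, imidazole, CH2Cl2, 0 °C to rt
Reagents that add atoms: tert-butyldimethylsilyl chloride, CC(C)(C)[Si](C)(C)Cl
Why: Silyl ether formation under neutral imidazole conditions generates no alkoxide, so a Payne rearrangement cannot scramble the quaternary centre (future C10), which is untouched.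

Step 2
Reactants: 2 (R)-tert-butyldimethyl[(2-methyloxiran-2-yl)methoxy]silane
Product: 4 (R)-3-(1,3-dithian-2-yl)-2-methylpropane-1,2-diol, via silyl ether 3 (not isolated)
Conditions: 1,3-dithiane, n-BuLi, THF, −30 °C; then 2, −20 to 0 °C; then Bu4NF, rt; H2O
Reagents that add atoms: 1,3-dithiane, C1CSCSC1
Why: Corey–Seebach epoxide opening: 2-lithio-1,3-dithiane attacks the CH2 terminus (C9) of the 2,2-disubstituted epoxide by SN2, leaving C10 untouched, and fluoride then removes the silyl group in the same flask.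

Step 3
Reactants: 4 (R)-3-(1,3-dithian-2-yl)-2-methylpropane-1,2-diol
Product: 5 (R)-3-(1,3-dithian-2-yl)-2-hydroxy-2-methylpropanal
Conditions: SO3·pyridine, DMSO, iPr2NEt, CH2Cl2, 0 °C
Reagents that add atoms: none
Why: Parikh–Doering oxidation converts only the primary alcohol (the tertiary one cannot be oxidised) and tolerates the thioacetal; the α-carbon is quaternary, so it cannot epimerise.

Step 4
Reactants: 5 (R)-3-(1,3-dithian-2-yl)-2-hydroxy-2-methylpropanal
Product: 6 (2R,3Z)-4-(1,3-dioxolan-2-yl)-1-(1,3-dithian-2-yl)-2-methylbut-3-en-2-ol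
Conditions: (1,3-dioxolan-2-ylmethyl)triphenylphosphonium bromide, KN(SiMe3)2, THF, −78 °C to rt
Reagents that add atoms: (1,3-dioxolan-2-ylmethyl)triphenylphosphonium bromide, [Br-].C1COC(C[P+](c2ccccc2)(c2ccccc2)c2ccccc2)O1
Why: Wittig olefination with a non-stabilised ylide under salt-free conditions should favour the Z-olefin through the kinetic cis-oxaphosphetane, giving the masked Z-enal unit C1=C2–C3.

Step 5
Reactants: 7 (S)-(5-oxooxolan-2-yl)methyl 4-methylbenzenesulfonate
Product: 8 (S)-5-(prop-2-en-1-yl)oxolan-2-one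
Conditions: CH2=CHMgBr, CuI, THF, −40 to −20 °C
Reagents that add atoms: vinylmagnesium bromide, C=C[Mg]Br
Why: Organocuprate SN2 displacement of the primary tosylate should install the allyl group (C5–C4=C15) without touching the C6 stereocentre or the lactone.

Step 6
Reactants: 8 (S)-5-(prop-2-en-1-yl)oxolan-2-one
Product: 11 (R)-5-(prop-2-en-1-yl)furan-2(5H)-one, via lithium enolate 9 (not isolated), via selenide 10 (not isolated)
Conditions: LiN(iPr)2, THF, −78 °C; PhSeBr; then H2O2, pyridine, CH2Cl2, 0 °C to rt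
Reagents that add atoms: none
Why: α-Selenenylation of the lactone enolate followed by selenoxide syn-elimination is the classical lactone-to-butenolide desaturation; C6 is not involved.

Step 7
Reactants: 6 (2R,3Z)-4-(1,3-dioxolan-2-yl)-1-(1,3-dithian-2-yl)-2-methylbut-3-en-2-ol and 11 (R)-5-(prop-2-en-1-yl)furan-2(5H)-one
Product: 14 all-trans 3-(hydroxymethyl)-4-(2-substituted 1,3-dithian-2-yl)-5-allyl lactone (3R,4S,5R), via dilithio dithiane 12 (not isolated), via lithium enolate 13 (not isolated)
Conditions: 6, t-BuLi (2.1 equiv), THF/HMPA, −78 °C; then 11, −78 °C; then CH2O (monomeric, THF), −78 to −40 °C; H2O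
Reagents that add atoms: formaldehyde, C=O
Why: Tandem conjugate addition–aldol (three-component coupling): the dithiane acyl-anion equivalent adds 1,4 to the butenolide anti to the C6 allyl group (sets C7), and the enolate is hydroxymethylated anti to the new C7 substituent (sets C11, removed later).

Step 8
Reactants: 14 all-trans hydroxymethyl lactone
Product: 15 tert-butyldiphenylsilyl ether of 14 at the primary hydroxyl (C13)
Conditions: TBDPSCl, imidazole, DMF, 0 °C
Reagents that add atoms: tert-butyldiphenylsilyl chloride, CC(C)(C)[Si](Cl)(c1ccccc1)c1ccccc1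
Why: Selective silylation of the primary alcohol (the tertiary C10 hydroxyl is too hindered) masks the future exocyclic methylene carbon C13, so that no acrylate dipolarophile is present later.

Step 9
Reactants: 15 silyl ether dithiane
Product: 16 C8 ketone (β-hydroxy ketone with the free C10 hydroxyl)
Conditions: MeI, CaCO3, MeCN/H2O (9:1), 45 °C
Reagents that add atoms: water, O
Why: Alkylative dithiane hydrolysis (S-methylation, then hydrolysis under CaCO3 buffering) should unveil the C8 ketone without cleaving the acetal; C7 keeps its trans arrangement, which is also the thermodynamic one.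

Step 10
Reactants: 16 C8 ketone
Product: 17 8,10-anti diol (8R)
Conditions: Me4NBH(OAc)3, MeCN/AcOH (1:1), −30 °C
Reagents that add atoms: none
Why: Evans–Saksena hydroxyl-directed reduction: the C10 hydroxyl binds the borohydride and delivers hydride through a chair in which the Z-alkenyl chain (larger than methyl) is equatorial, which should give the 1,3-anti diol and so the 8R carbinol.

Step 11
Reactants: 17 8,10-anti diol
Product: 18 C8 angelate (C10 hydroxyl free)
Conditions: angelic acid, 2,4,6-trichlorobenzoyl chloride, Et3N, toluene, rt; then 17, DMAP, 60 °C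
Reagents that add atoms: angelic acid, C/C=C(/C)C(=O)O
Why: Yamaguchi esterification through the mixed anhydride acylates only the secondary C8 hydroxyl (the tertiary one is inert) and is a standard way to make angelates without Z-to-E isomerisation.

Step 12
Reactants: 18 C8 angelate
Product: 19 lactol (5-hydroxy-2-methyl-2,5-dihydrofuran-2-yl unit from C10–O and C3)
Conditions: PPTS, acetone/H2O (5:1), 50 °C
Reagents that add atoms: water, O
Why: Acid-catalysed acetal hydrolysis with participation of the C10 hydroxyl should give the cyclic hemiacetal, which locks the Z-geometry of C1=C2 in a five-membered ring.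

Step 13
Reactants: 19 lactol
Product: 20 Z-γ-hydroxy enal oxime
Conditions: NH2OH·HCl, pyridine, EtOH, 0 °C to rt
Reagents that add atoms: hydroxylamine hydrochloride, NO.Cl
Why: Oxime formation: hydroxylamine condenses with the open aldehyde form of the lactol far faster than it attacks the lactone or the hindered enoate.

Step 14
Reactants: 20 oxime
Product: 22 oxime with the C10 hydroxyl as its triethylsilyl ether, via bis-silyl oxime 21 (not isolated)
Conditions: TESOTf (2.4 equiv), 2,6-lutidine, CH2Cl2, −78 to 0 °C; then MeOH, K2CO3 (cat.), 0 °C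
Reagents that add atoms: triethylsilyl trifluoromethanesulfonate, CC[Si](CC)(CC)OS(=O)(=O)C(F)(F)F
Why: Silyl triflate silylation protects the tertiary C10 hydroxyl, which would otherwise add to the nitrile oxide carbon, and the labile O-silyl oxime formed alongside is cleaved by brief methanolysis.

Step 15
Reactants: 22 silylated oxime
Product: 25 ten-membered-ring 2-isoxazoline (C3–C4 and O–C15 formed), via hydroximoyl chloride 23 (not isolated), via nitrile oxide 24 (not isolated)
Conditions: N-chlorosuccinimide, DMF, 0 °C to rt; then slow addition (syringe pump, 12 h) to Et3N, toluene, 80 °C, final 1 mM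
Reagents that add atoms: none
Why: Chlorination of the aldoxime and dehydrochlorination give the Z-alkenyl nitrile oxide 24, which undergoes a concerted, asynchronous intramolecular 1,3-dipolar cycloaddition to the terminal C4=C15 olefin, forming C3–C4 and O–C15 in one event (closest known reaction type: intramolecular nitrile oxide–alkene cycloaddition as used for medium rings and macrocycles). The ten-membered carbocycle closes in the fused mode, the chain closing on the internal olefin carbon C4, and the five-membered 2-isoxazoline closes through the O–C15 bond of the same cycloaddition. The new stereocentre C4 is controlled by C6: in the fused transition state the C3–C4–C5–C6–C7 segment is extended and C15 with the incoming oxygen lies on the side of H-6, not of the lactone C6–O bond, which avoids a syn-pentane contact and should give 4R. The step needs fused over bridged regiochemistry (C3 to C4, not to C15); the Z-C1=C2 olefin and the trans-fused lactone hold C3 over C4, and the bridged alternative would need an eleven-membered ring with a bridgehead C=N and the N–O unit inside the ring, a mode that medium-ring nitrile oxide cycloadditions are expected to avoid. It also needs chemoselectivity (exocyclic methylene masked as CH2OSi, inert trisubstituted angelate olefin, silylated C10 hydroxyl) and cyclisation over furoxan dimerisation (slow addition at high dilution).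

Step 16
Reactants: 25 macrocyclic isoxazoline
Product: 26 diol (C10–OH and C13H2OH free)
Conditions: HF·pyridine, pyridine/THF, 0 °C to rt
Reagents that add atoms: none
Why: Fluoride-mediated desilylation removes both silyl ethers, while the isoxazoline, lactone and angelate are stable to buffered HF·pyridine.

Step 17
Reactants: 26 diol
Product: 28 α-methylene lactone isoxazoline, via mesylate 27 (not isolated)
Conditions: MsCl, Et3N (excess), CH2Cl2, 0 °C to rt
Reagents that add atoms: none
Why: Mesylation of the only primary alcohol followed by E1cB β-elimination with the excess amine is the standard unmasking of an α-methylene-γ-butyrolactone; the tertiary C10 hydroxyl does not react.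

Step 18
Reactants: 28 α-methylene lactone isoxazoline
Product: 29 target
Conditions: Mo(CO)6, MeCN/H2O (15:1), 80 °C
Reagents that add atoms: water, O
Why: Mo(CO)6-mediated reductive N–O cleavage of the 2-isoxazoline and hydrolysis of the β-hydroxy imine in the same pot should unveil the C3 ketone and C15 alcohol without reducing the olefins; C4 is untouched.

**Compound list**
1 | (S)-(2-methyloxiran-2-yl)methanol [(S)-2-methylglycidol] | OC[C@@]1(C)CO1 | starting material
2 | (R)-tert-butyldimethyl[(2-methyloxiran-2-yl)methoxy]silane (spatial arrangement of 1 retained) | CC(C)(C)[Si](C)(C)OC[C@@]1(C)CO1 | intermediate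
3 | (R)-1-[(tert-butyldimethylsilyl)oxy]-3-(1,3-dithian-2-yl)-2-methylpropan-2-ol, present as its lithium alkoxide | CC(C)(C)[Si](C)(C)OC[C@](C)(O)CC1SCCCS1 | intermediate
4 | (R)-3-(1,3-dithian-2-yl)-2-methylpropane-1,2-diol | OC[C@](C)(O)CC1SCCCS1 | intermediate
5 | (R)-3-(1,3-dithian-2-yl)-2-hydroxy-2-methylpropanal | O=C[C@](C)(O)CC1SCCCS1 | intermediate
6 | (2R,3Z)-4-(1,3-dioxolan-2-yl)-1-(1,3-dithian-2-yl)-2-methylbut-3-en-2-ol | S1CCCSC1C[C@@](C)(O)/C=C\C2OCCO2 | intermediate
7 | (S)-(5-oxooxolan-2-yl)methyl 4-methylbenzenesulfonate | Cc1ccc(cc1)S(=O)(=O)OC[C@@H]1CCC(=O)O1 | starting material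
8 | (S)-5-(prop-2-en-1-yl)oxolan-2-one | O=C1CC[C@@H](CC=C)O1 | intermediate
9 | lithium enolate of 8 | [Li]OC1=CC[C@@H](CC=C)O1 | intermediate
10 | (5R)-3-(phenylselanyl)-5-(prop-2-en-1-yl)oxolan-2-one, both C3 epimers | O=C1C([Se]c2ccccc2)C[C@@H](CC=C)O1 | intermediate
11 | (R)-5-(prop-2-en-1-yl)furan-2(5H)-one | O=C1C=C[C@@H](CC=C)O1 | intermediate
12 | dilithio derivative of 6 (lithium alkoxide at C10, lithium on the dithiane carbon C8) | [Li]C1(SCCCS1)C[C@@](C)(O[Li])/C=C\C2OCCO2 | intermediate
13 | lithium lactone enolate from 1,4-addition of 12 to 11 (C7 trans to the C6 allyl group) | C1=C(O[Li])O[C@H](CC=C)[C@H]1C2(SCCCS2)C[C@@](C)(O[Li])/C=C\C3OCCO3 | intermediate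
14 | (3R,4S,5R)-4-{2-[(2R,3Z)-4-(1,3-dioxolan-2-yl)-2-hydroxy-2-methylbut-3-en-1-yl]-1,3-dithian-2-yl}-3-(hydroxymethyl)-5-(prop-2-en-1-yl)oxolan-2-one (all-trans) | OC[C@@H]1C(=O)O[C@H](CC=C)[C@H]1C2(SCCCS2)C[C@@](C)(O)/C=C\C3OCCO3 | intermediate
15 | (3R,4S,5R)-3-{[tert-butyl(diphenyl)silyl]oxymethyl} analogue of 14 (tertiary hydroxyl free) | CC(C)(C)[Si](c4ccccc4)(c5ccccc5)OC[C@@H]1C(=O)O[C@H](CC=C)[C@H]1C2(SCCCS2)C[C@@](C)(O)/C=C\C3OCCO3 | intermediate
16 | (3R,4S,5R)-3-{[tert-butyl(diphenyl)silyl]oxymethyl}-4-[(3R,4Z)-5-(1,3-dioxolan-2-yl)-3-hydroxy-3-methylpent-4-enoyl]-5-(prop-2-en-1-yl)oxolan-2-one | CC(C)(C)[Si](c4ccccc4)(c5ccccc5)OC[C@@H]1C(=O)O[C@H](CC=C)[C@H]1C(=O)C[C@@](C)(O)/C=C\C2OCCO2 | intermediate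
17 | (3R,4R,5R)-3-{[tert-butyl(diphenyl)silyl]oxymethyl}-4-[(1R,3R,4Z)-5-(1,3-dioxolan-2-yl)-1,3-dihydroxy-3-methylpent-4-en-1-yl]-5-(prop-2-en-1-yl)oxolan-2-one (8,10-anti diol; same spatial arrangement in the lactone as 16) | CC(C)(C)[Si](c4ccccc4)(c5ccccc5)OC[C@@H]1C(=O)O[C@H](CC=C)[C@H]1[C@H](O)C[C@@](C)(O)/C=C\C2OCCO2 | intermediate
18 | (1R,3R,4Z)-1-[(3R,4S,5R)-3-{[tert-butyl(diphenyl)silyl]oxymethyl}-2-oxo-5-(prop-2-en-1-yl)oxolan-4-yl]-5-(1,3-dioxolan-2-yl)-3-hydroxy-3-methylpent-4-en-1-yl (2Z)-2-methylbut-2-enoate | CC(C)(C)[Si](c4ccccc4)(c5ccccc5)OC[C@@H]1C(=O)O[C@H](CC=C)[C@H]1[C@H](OC(=O)/C(C)=C\C)C[C@@](C)(O)/C=C\C2OCCO2 | intermediate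
19 | lactol of 18: (1R)-1-[the same lactone as in 18]-2-[(2R)-5-hydroxy-2-methyl-2,5-dihydrofuran-2-yl]ethyl (2Z)-2-methylbut-2-enoate, both anomers | CC(C)(C)[Si](c4ccccc4)(c5ccccc5)OC[C@@H]1C(=O)O[C@H](CC=C)[C@H]1[C@H](OC(=O)/C(C)=C\C)C[C@@]2(C)OC(O)C=C2 | intermediate
20 | (1R,3R,4Z)-1-[the same lactone as in 18]-3-hydroxy-6-(hydroxyimino)-3-methylhex-4-en-1-yl (2Z)-2-methylbut-2-enoate | CC(C)(C)[Si](c4ccccc4)(c5ccccc5)OC[C@@H]1C(=O)O[C@H](CC=C)[C@H]1[C@H](OC(=O)/C(C)=C\C)C[C@@](C)(O)/C=C\C=NO | intermediate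
21 | 20 carrying SiEt3 on the C10 oxygen and on the oxime oxygen | CC(C)(C)[Si](c4ccccc4)(c5ccccc5)OC[C@@H]1C(=O)O[C@H](CC=C)[C@H]1[C@H](OC(=O)/C(C)=C\C)C[C@@](C)(O[Si](CC)(CC)CC)/C=C\C=NO[Si](CC)(CC)CC | intermediate
22 | 20 with the C10 hydroxyl as its triethylsilyl ether (free oxime) | CC(C)(C)[Si](c4ccccc4)(c5ccccc5)OC[C@@H]1C(=O)O[C@H](CC=C)[C@H]1[C@H](OC(=O)/C(C)=C\C)C[C@@](C)(O[Si](CC)(CC)CC)/C=C\C=NO | intermediate
23 | hydroximoyl chloride of 22 (C3(Cl)=N–OH) | CC(C)(C)[Si](c4ccccc4)(c5ccccc5)OC[C@@H]1C(=O)O[C@H](CC=C)[C@H]1[C@H](OC(=O)/C(C)=C\C)C[C@@](C)(O[Si](CC)(CC)CC)/C=C\C(Cl)=NO | intermediate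
24 | nitrile oxide of 22 (Z-alkenyl C3≡N–O) | CC(C)(C)[Si](c4ccccc4)(c5ccccc5)OC[C@@H]1C(=O)O[C@H](CC=C)[C@H]1[C@H](OC(=O)/C(C)=C\C)C[C@@](C)(O[Si](CC)(CC)CC)/C=C\C#[N+][O-] | intermediate
25 | ten-membered-ring 2-isoxazoline: skeleton of 29 with C3=N–O–C15H2 in place of the C3 ketone and C15 hydroxyl, C8 angelate, C10 OSiEt3, C11–H (11R) bearing C13H2OSi(t-Bu)Ph2, Z-C1=C2; C4, C6, C7, C8, C10 arranged as in 29 | CC(C)(C)[Si](c4ccccc4)(c5ccccc5)OC[C@@H]1C(=O)O[C@@H]2C[C@H]3CON=C3/C=C\[C@](C)(O[Si](CC)(CC)CC)C[C@@H](OC(=O)/C(C)=C\C)[C@@H]12 | intermediate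
26 | 25 without the silyl groups (C10–OH, C13H2OH) | OC[C@@H]1C(=O)O[C@@H]2C[C@H]3CON=C3/C=C\[C@](C)(O)C[C@@H](OC(=O)/C(C)=C\C)[C@@H]12 | intermediate
27 | C13 methanesulfonate of 26 | CS(=O)(=O)OC[C@@H]1C(=O)O[C@@H]2C[C@H]3CON=C3/C=C\[C@](C)(O)C[C@@H](OC(=O)/C(C)=C\C)[C@@H]12 | intermediate
28 | α-methylene lactone isoxazoline: 29 with C3=N–O–C15H2 in place of the C3 ketone and C15 hydroxyl | C=C1C(=O)O[C@@H]2C[C@H]3CON=C3/C=C\[C@](C)(O)C[C@@H](OC(=O)/C(C)=C\C)[C@@H]12 | intermediate
29 | (1Z,4S,6R,7S,8R,10R)-8-[(2Z)-2-methylbut-2-enoyloxy]-10,15-dihydroxy-3-oxogermacra-1,11(13)-dien-12,6-olide | C=C1C(=O)O[C@@H]2C[C@@H](CO)C(=O)/C=C\[C@](C)(O)C[C@@H](OC(=O)/C(C)=C\C)[C@@H]12 | target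

**Count and risks**
Total steps: 18. Longest linear sequence: 16 steps (steps 1–4 and 7–18, from 1); the branch from 7 (steps 5–6, then 7–18) runs 14 steps.

Steps most likely to fail:

1. Step 15. What may go wrong: cycloaddition in the bridged sense (C3 bonding to C15), attack on the wrong olefin face, or dimerisation of the nitrile oxide instead of ring closure. Fallback (sets out from 18, comes back at 25): the same C3–C4 bond is closed by an intramolecular Nozaki–Hiyama–Kishi reaction and the isoxazoline is then built by condensation. 18 is silylated at the C10 hydroxyl (TESOTf, 2,6-lutidine, −78 °C) to the triethylsilyl ether F1. Wacker oxidation of the terminal olefin under non-acidic conditions (Pd(quinox)Cl2, AgSbF6, aqueous t-BuOOH) gives the C4 methyl ketone F2. Kinetic enolisation (KN(SiMe3)2, −78 °C) and trapping with N-(5-chloropyridin-2-yl)bis(trifluoromethanesulfonimide) give the 2-triflyloxy-1-alkene F3. Mild acetal hydrolysis (PPTS, wet acetone) gives the Z-enal F4. CrCl2 with catalytic NiCl2 in DMSO/THF at high dilution should close the ten-membered ring to the macrocyclic allylic alcohol F5 (C3 carbinol, C4=C15 exocyclic methylene). Dess–Martin oxidation gives the cross-conjugated dienone F6. Hydroxylamine hydrochloride/pyridine then forms the C3 oxime, whose oxygen adds to C15 in conjugate fashion to give 25; C4 is set on protonation and can be equilibrated with weak base if needed.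

2. Step 7. What may go wrong: quenching of the hindered dithiane anion by proton transfer (γ-hydrogen of the butenolide), or failure of the crowded enolate to capture formaldehyde (reversal, oligomer formation). Fallback (sets out from 6 and 11, comes back at 14): the two bond formations are separated. The conjugate addition is run as in step 7 but quenched with NH4Cl, and the conjugate adduct F7 is isolated. Its lithium enolate is then formed on purpose (LiN(iPr)2, 2.2 equiv, −78 °C) and hydroxymethylated with monomeric formaldehyde, anti to the C7 substituent, to give 14.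

3. Step 10. What may go wrong: hydride delivery in the wrong sense or with low selectivity, because methyl and the alkenyl chain on C10 differ little in size. Fallback (sets out from 16, comes back at 18): the ketone is reduced under chelation control with external hydride (Et2BOMe, NaBH4, THF/MeOH, −78 °C; Narasaka–Prasad) to obtain the 8-epimeric diol F8 on purpose. F8 is then esterified with angelic acid under Mitsunobu conditions (PPh3, diisopropyl azodicarboxylate), which inverts C8 and installs the angelate in one operation, giving 18 directly.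

**Further compounds**
F1 | step 15 | C10 triethylsilyl ether of 18 | CC(C)(C)[Si](c4ccccc4)(c5ccccc5)OC[C@@H]1C(=O)O[C@H](CC=C)[C@H]1[C@H](OC(=O)/C(C)=C\C)C[C@@](C)(O[Si](CC)(CC)CC)/C=C\C2OCCO2
F2 | step 15 | F1 with the allyl group oxidised to a 2-oxopropyl group (C4 methyl ketone) | CC(C)(C)[Si](c4ccccc4)(c5ccccc5)OC[C@@H]1C(=O)O[C@H](CC(C)=O)[C@H]1[C@H](OC(=O)/C(C)=C\C)C[C@@](C)(O[Si](CC)(CC)CC)/C=C\C2OCCO2
F3 | step 15 | 2-(trifluoromethanesulfonyloxy)prop-2-en-1-yl analogue of F2 (C4 enol triflate, C15 = CH2) | CC(C)(C)[Si](c4ccccc4)(c5ccccc5)OC[C@@H]1C(=O)O[C@H](CC(=C)OS(=O)(=O)C(F)(F)F)[C@H]1[C@H](OC(=O)/C(C)=C\C)C[C@@](C)(O[Si](CC)(CC)CC)/C=C\C2OCCO2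
F4 | step 15 | Z-enal from F3 (C3 aldehyde, acetal removed) | CC(C)(C)[Si](c4ccccc4)(c5ccccc5)OC[C@@H]1C(=O)O[C@H](CC(=C)OS(=O)(=O)C(F)(F)F)[C@H]1[C@H](OC(=O)/C(C)=C\C)C[C@@](C)(O[Si](CC)(CC)CC)/C=C\C=O
F5 | step 15 | macrocyclic allylic alcohol: ten-membered ring with C3–OH (either epimer), C4=C15H2, Z-C1=C2, C8 angelate, C10 OSiEt3, C13H2OSi(t-Bu)Ph2 | CC(C)(C)[Si](c4ccccc4)(c5ccccc5)OC[C@@H]1C(=O)O[C@@H]2CC(=C)C(O)/C=C\[C@](C)(O[Si](CC)(CC)CC)C[C@@H](OC(=O)/C(C)=C\C)[C@@H]12
F6 | step 15 | cross-conjugated dienone from F5 (C3 ketone, C4=C15H2) | CC(C)(C)[Si](c4ccccc4)(c5ccccc5)OC[C@@H]1C(=O)O[C@@H]2CC(=C)C(=O)/C=C\[C@](C)(O[Si](CC)(CC)CC)C[C@@H](OC(=O)/C(C)=C\C)[C@@H]12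
F7 | step 7 | (4S,5R)-4-{2-[(2R,3Z)-4-(1,3-dioxolan-2-yl)-2-hydroxy-2-methylbut-3-en-1-yl]-1,3-dithian-2-yl}-5-(prop-2-en-1-yl)oxolan-2-one | C1C(=O)O[C@H](CC=C)[C@H]1C2(SCCCS2)C[C@@](C)(O)/C=C\C3OCCO3
F8 | step 10 | C8 epimer of 17 (8,10-syn diol) | CC(C)(C)[Si](c4ccccc4)(c5ccccc5)OC[C@@H]1C(=O)O[C@H](CC=C)[C@H]1[C@@H](O)C[C@@](C)(O)/C=C\C2OCCO2
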